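At 4.0 min I read D in Friday's, Tuesday's, Monday's and Thursday's set-ups, each holding the same charge of G and X.

| flask | G | X | remark | time |
|---|---|---|---|---|
| maple | 0.050 M | 0.10 M | run made earlier |  |
| alder | 0.070 M | 0.10 M | run made earlier |  |
| birch | 0.11 M | 0.10 M | run made earlier |  |
| Friday's | 0.050 M | 0.100 M (fed, over 4.00 min) | a stirred flask in which X is dosed at a steady rate over 4.00 min without added volume, worked up at 4.0 min | 4.0 min |
| Tuesday's | 0.050 M | 0.100 M | one stirred flow tank at steady state, fed with the mixture as stated, mean residence time 4.0 min |  |
| Monday's | 0.050 M | 0.100 M | a closed flask charged with all of it at once and left for 4.0 min | 4.0 min |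
| Thursday's | 0.050 M | 0.100 M | plug flow through a tube for 4.0 min, no back-mixing | 4.0 min |

- maple (time / min: D / %): 0.667: 40.0; 1.33: 29.0; 2.00: 19.6; 2.50: 16.8
- alder (time / min: D / %): 0.667: 35.5; 1.33: 25.2; 2.00: 18.4; 2.50: 15.5
- birch (time / min: D / %): 0.200: 29.6; 0.417: 32.0; 1.00: 23.4; 2.50: 11.5

(each reading ± 0.5 percentage points)

- the stated concentrations are those of everything mixed, before any reaction; amounts are the same in each set-up
- the earlier runs were read with a standard deviation of 0.5 percentage points
- the feed brings no volume worth counting
- the earlier runs were made in a closed, stirred flask

1. the set-up with the highest amount of D at the outlet or at the end, in percent of the G put in ("none" if the first two lie within 2 percentage points) (Friday's / Tuesday's / Monday's / Thursday's / none)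
2. amount of D at the outlet or at the end, in percent of the G put in, Friday's
3. amount of D at the outlet or at the end, in percent of the G put in, Tuesday's
4. amount of D at the outlet or at the end, in percent of the G put in, Monday's
5. amount of D at the outlet or at the end, in percent of the G put in, Thursday's

I keep a ledger of G, the limiting reagent at 2.00 equivalents of X, and follow one molecule through two forks. The maple run falls from 40.0 % to 16.8 % between 0.667 min and 2.50 min, which gives 0.473 min⁻¹, and this is my fade rate, the fraction of the standing D lost per minute. The birch run reads 0.474 min⁻¹, so I carry the rate across charges and vessels, as a reading and a bet.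

The first entry is the entry into D: running maple back to zero time books 54.8 % of G into D and 45.2 % elsewhere. The second entry is survival, and it depends on the age of a D at the reading. In Monday's flask and Thursday's tube I take a D as about 4.0 min old, so its chance is 15.1 %. In Tuesday's tank ages spread around the residence time, so the chance is 34.6 %. In Friday's flask I take D as made evenly during the feed, so the chance is 44.9 %, more than in the tank. The books close at 8.27 % for Monday's and Thursday's, 19.0 % for Tuesday's and 24.6 % for Friday's, so I commit to Friday's.

The forecast instead names Tuesday's, with 29 % there, 3 % for Friday's and 8.4 % for Monday's and Thursday's, on the ground that “Dosing starves G of X”.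

The simulation gives 24.2 % for Friday's, 16.8 % for Tuesday's, 9.67 % for Monday's and 9.67 % for Thursday's, so the best is Friday's.

    G + X ⇌ D + J (K = 0.679, k = 0.510 L mol⁻¹ s⁻¹)
    X + L → E + J (k = 0.0119 L mol⁻¹ s⁻¹)
    G + X → L + J (k = 0.0779 L mol⁻¹ s⁻¹)
    X + D → E + J (k = 0.117 L mol⁻¹ s⁻¹)

The slow dosing of X is a part of the reason for Friday's lead over Monday's: with the same charge given at once, D ends at 9.67 % against 24.2 %. Part of what holds D down in Thursday's tube is the reverse step together with the turning of X + D into E + J: D ends at 9.67 %, but at 35.3 % without the first and at 30.7 % without the second. I use the same survival chance on a neighbour of Friday's charged with 0.12 M of G. Birch, at 0.11 M of G, is the nearest run: its 23.4 % at 1.00 min, run back at 0.473 min⁻¹, books 37.6 % into D, and 44.9 % of that is 16.9 %. That neighbour ends with 17.7 % of D.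

The earlier runs and the new flask are simulated from invented constants, noise included.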